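## Retrosynthetic overview

1. The C40 chain is cut at C11=C12 and C11'=C12' (two Wittig reactions): ring-A C15 keto-phosphonium salt + C10 trienedial + ring-B C15 phosphonium salt, joined in the last three steps.
2. Both C15 salts come from one C15 vinyl carbinol (C13 enone + vinyl Grignard; enone from the ring aldehyde + acetonylidene ylide). Ring A: desilylation, MnO2, salt formation. Ring B: salt formation with the silyl ether kept.
3. The ring aldehyde comes from a trans hydroxy ester made by face-selective hydride reduction of the racemic keto ester and resolved as its camphanate.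
4. The C10 dialdehyde comes from (E)-1,4-dibromobut-2-ene (Arbuzov), double Horner–Wadsworth–Emmons reaction with methylglyoxal dimethyl acetal, and hydrolysis.
5. Ring formation: a single cyclohexenone annulation (mesityl oxide + methyl acetoacetate) in the first step; this ring becomes ring B and, after oxidation, ring A. No ring is formed later.

Assumption: the target is read as all-E (6R,3'R,6'R)-3'-hydroxy-ε,ε-caroten-3-one; racemic compounds are drawn as the enantiomer that is carried on; all polyene steps are run under argon in dim light.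

## Route

Step 1
Reactants: 1 mesityl oxide (4-methylpent-3-en-2-one); 2 methyl acetoacetate
Product: 4 methyl 2,6,6-trimethyl-4-oxocyclohex-2-ene-1-carboxylate (racemic), via Michael adduct 3 (not isolated)
Conditions: ZnCl2 (0.3 equiv), heptane/toluene, reflux, Dean–Stark, 48 h
Reagents that add atoms: none
Why: Lewis-acid-promoted Michael addition of the acetoacetate to the β-carbon of mesityl oxide followed by intramolecular aldol condensation (Robinson-type annulation) builds the trimethylcyclohexenone with the ester on the future C6, the stereocentre being formed racemic.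

Step 2
Reactants: 4 methyl 2,6,6-trimethyl-4-oxocyclohex-2-ene-1-carboxylate (racemic)
Product: 5 methyl (1R*,4R*)-4-hydroxy-2,6,6-trimethylcyclohex-2-ene-1-carboxylate (racemic trans alcohol)
Conditions: LiBH(s-Bu)3 (1.1 equiv), THF, −78 °C; H2O quench; chromatography to remove the minor cis isomer
Reagents that add atoms: none
Why: 1,2-Reduction of the β-methyl enone by a bulky hydride, which enters anti to the pseudoaxial C6 methyl group (itself anti to the pseudoaxial ester), so the hydroxyl ends up trans to the ester (relative configuration only).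

Step 3
Reactants: 5 methyl (1R*,4R*)-4-hydroxy-2,6,6-trimethylcyclohex-2-ene-1-carboxylate (racemic)
Product: 6 methyl (1R,4R)-4-{[(1S,4R)-4,7,7-trimethyl-3-oxo-2-oxabicyclo[2.2.1]heptane-1-carbonyl]oxy}-2,6,6-trimethylcyclohex-2-ene-1-carboxylate (single diastereomer)
Conditions: (1S,4R)-camphanic chloride (1.1 equiv), pyridine, 4-(dimethylamino)pyridine (cat.), CH2Cl2, 0 °C → rt; fractional crystallisation (hexane/EtOAc), mother liquor by chromatography
Reagents that add atoms: (1S,4R)-camphanic chloride, CC1(C)[C@@]2(C)CC[C@@]1(OC2=O)C(Cl)=O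
Why: Acylation turns the two enantiomers into diastereomeric camphanates that are separated (classical resolution, configuration confirmed by X-ray against the known camphanoyl centres), which fixes both ring stereocentres as (1R,4R).

Step 4
Reactants: 6 the (1R,4R) camphanate
Product: 7 methyl (1R,4R)-4-hydroxy-2,6,6-trimethylcyclohex-2-ene-1-carboxylate
Conditions: K2CO3 (0.2 equiv), MeOH, rt
Reagents that add atoms: none
Why: Base-catalysed transesterification removes the auxiliary as its methyl ester while the hindered ring methyl ester is unchanged and the non-conjugated C1–H is not epimerised by carbonate.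

Step 5
Reactants: 7 methyl (1R,4R)-4-hydroxy-2,6,6-trimethylcyclohex-2-ene-1-carboxylate
Product: 8 methyl (1R,4R)-4-[(tert-butyldimethylsilyl)oxy]-2,6,6-trimethylcyclohex-2-ene-1-carboxylate
Conditions: TBSCl, imidazole, DMF, rt
Reagents that add atoms: tert-butyldimethylsilyl chloride, CC(C)(C)[Si](C)(C)Cl
Why: Standard silylation protects the allylic alcohol against the hydride, Grignard and acid steps that follow, without touching either stereocentre.

Step 6
Reactants: 8 the silyl ether ester
Product: 9 [(1R,4R)-4-[(tert-butyldimethylsilyl)oxy]-2,6,6-trimethylcyclohex-2-en-1-yl]methanol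
Conditions: LiAlH4, Et2O, 0 °C → rt; H2O/NaOH work-up
Reagents that add atoms: none
Why: Hydride reduction of the hindered ester to the primary alcohol is clean and non-epimerising, and is more reliable here than a partial reduction to the aldehyde.

Step 7
Reactants: 9 the primary alcohol
Product: 10 (1R,4R)-4-[(tert-butyldimethylsilyl)oxy]-2,6,6-trimethylcyclohex-2-ene-1-carbaldehyde
Conditions: Dess–Martin periodinane, CH2Cl2, 0 °C → rt; used at once
Reagents that add atoms: none
Why: Dess–Martin oxidation is fast and nearly neutral, so the β,γ-unsaturated aldehyde is neither epimerised at its α-carbon nor isomerised into conjugation.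

Step 8
Reactants: 11 chloroacetone (1-chloropropan-2-one)
Product: 12 (2-oxopropyl)triphenylphosphonium chloride
Conditions: PPh3, CHCl3, reflux
Reagents that add atoms: triphenylphosphine, c1ccccc1P(c1ccccc1)c1ccccc1
Why: SN2 quaternisation of the phosphine by the activated α-chloro ketone.

Step 9
Reactants: 12 (2-oxopropyl)triphenylphosphonium chloride
Product: 13 1-(triphenyl-λ5-phosphanylidene)propan-2-one
Conditions: aq. NaOH (1 equiv), H2O/CH2Cl2, rt
Reagents that add atoms: none
Why: Deprotonation of the acidic keto-phosphonium salt gives the isolable stabilised ylide.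

Step 10
Reactants: 10 the ring aldehyde; 13 the acetonylidene ylide
Product: 14 (3E)-4-[(1R,4R)-4-[(tert-butyldimethylsilyl)oxy]-2,6,6-trimethylcyclohex-2-en-1-yl]but-3-en-2-one
Conditions: toluene, 100 °C, 36 h
Reagents that add atoms: none
Why: Wittig olefination with a stabilised, non-basic ylide gives the E-enone (C7=C8) and leaves the epimerisable centre next to the aldehyde untouched.

Step 11
Reactants: 14 the C13 enone
Product: 15 (1E)-1-[(1R,4R)-4-[(tert-butyldimethylsilyl)oxy]-2,6,6-trimethylcyclohex-2-en-1-yl]-3-methylpenta-1,4-dien-3-ol (both epimers at the carbinol carbon)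
Conditions: CH2=CHMgBr (1.3 equiv), THF, −20 → 0 °C; H2O quench
Reagents that add atoms: vinylmagnesium bromide, C=C[Mg]Br
Why: 1,2-Grignard addition to the β-hindered methyl ketone gives the tertiary vinyl carbinol, whose new centre need not be controlled because it is destroyed in the following step.

Step 12
Reactants: 15 the C15 vinyl carbinol
Product: 16 [(2E,4E)-5-[(1R,4R)-4-[(tert-butyldimethylsilyl)oxy]-2,6,6-trimethylcyclohex-2-en-1-yl]-3-methylpenta-2,4-dien-1-yl]triphenylphosphonium bromide
Conditions: PPh3·HBr (1.05 equiv), CH2Cl2, 0 °C → rt; crystallise (EtOAc/Et2O) to remove the minor 2Z salt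
Reagents that add atoms: triphenylphosphine hydrobromide, [Br-].c1ccccc1[PH+](c1ccccc1)c1ccccc1
Why: The doubly allylic tertiary alcohol ionises far more easily than the silylated ring allylic ether, and the phosphine traps the pentadienyl cation at its unhindered terminus (SN1' with allylic transposition), the ring stereocentres being untouched.

Step 13
Reactants: 15 the C15 vinyl carbinol
Product: 17 (1R,4R)-4-[(1E)-3-hydroxy-3-methylpenta-1,4-dien-1-yl]-3,5,5-trimethylcyclohex-2-en-1-ol (both side-chain epimers)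
Conditions: Bu4NF, THF, rt
Reagents that add atoms: none
Why: Fluoride cleaves the silyl ether and there is no carbonyl group that could make the C6 proton acidic.

Step 14
Reactants: 17 the diol
Product: 18 (4R)-4-[(1E)-3-hydroxy-3-methylpenta-1,4-dien-1-yl]-3,5,5-trimethylcyclohex-2-en-1-one
Conditions: activated MnO2 (20 equiv), CH2Cl2, rt
Reagents that add atoms: none
Why: MnO2 oxidises only the secondary allylic ring alcohol (the tertiary alcohol cannot be oxidised) under neutral heterogeneous conditions, so the now vinylogously acidic C6 centre keeps its R configuration.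

Step 15
Reactants: 18 the keto vinyl carbinol
Product: 19 [(2E,4E)-3-methyl-5-[(1R)-2,6,6-trimethyl-4-oxocyclohex-2-en-1-yl]penta-2,4-dien-1-yl]triphenylphosphonium bromide
Conditions: PPh3·HBr (1.05 equiv), CH2Cl2, 0 °C → rt; crystallise
Reagents that add atoms: triphenylphosphine hydrobromide, [Br-].c1ccccc1[PH+](c1ccccc1)c1ccccc1
Why: Same SN1' salt formation as in step 12; the mildly acidic, base-free medium does not enolise the enone toward C6 and the phosphine captures the cation faster than it can lose the C6 proton.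

Step 16
Reactants: 20 (E)-1,4-dibromobut-2-ene
Product: 21 tetramethyl [(2E)-but-2-ene-1,4-diyl]bis(phosphonate)
Conditions: P(OMe)3 (2.5 equiv), neat, 110 °C, MeBr distilled off
Reagents that add atoms: trimethyl phosphite, COP(OC)OC
Why: Double Michaelis–Arbuzov reaction of the allylic dibromide, with the E double bond retained.

Step 17
Reactants: 21 the bis(phosphonate); 22 1,1-dimethoxypropan-2-one (methylglyoxal dimethyl acetal, 2.1 equiv)
Product: 24 (2E,4E,6E)-1,1,8,8-tetramethoxy-2,7-dimethylocta-2,4,6-triene, via monoolefination phosphonate 23 (not isolated)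
Conditions: KOtBu (2.2 equiv), THF, −20 °C → rt
Reagents that add atoms: none
Why: Twofold Horner–Wadsworth–Emmons olefination of the activated α,α-dialkoxy ketone builds the C10 triene, E being favoured and residual Z isomers converging in the next step.

Step 18
Reactants: 24 the bis(acetal)
Product: 26 (2E,4E,6E)-2,7-dimethylocta-2,4,6-trienedial, via monoacetal aldehyde 25 (not isolated)
Conditions: 1 M aq. H2SO4 (cat.), THF/H2O, rt; crystallise
Reagents that add atoms: water, O
Why: Acid hydrolysis of the allylic acetals, during which the conjugated dialdehyde equilibrates to the crystalline all-E isomer.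

Step 19
Reactants: 16 the ring-B C15 phosphonium salt; 26 the C10 dialdehyde (2.5 equiv)
Product: 28 (2E,4E,6E,8E,10E,12E)-13-[(1R,4R)-4-[(tert-butyldimethylsilyl)oxy]-2,6,6-trimethylcyclohex-2-en-1-yl]-2,7,11-trimethyltrideca-2,4,6,8,10,12-hexaenal, via ylide 27 (not isolated)
Conditions: NaOMe (1.05 equiv, added slowly), CH2Cl2/MeOH, 0 °C → rt; then heptane, 90 °C (Z → E); excess 26 recovered
Reagents that add atoms: none
Why: Wittig olefination in which the ylide is generated in the presence of excess dialdehyde, so that only one formyl group reacts (the C25 product is a less electrophilic polyenal), and the new C11'=C12' bond is equilibrated to E by warming.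

Step 20
Reactants: 28 the silylated C25 aldehyde
Product: 29 (2E,4E,6E,8E,10E,12E)-13-[(1R,4R)-4-hydroxy-2,6,6-trimethylcyclohex-2-en-1-yl]-2,7,11-trimethyltrideca-2,4,6,8,10,12-hexaenal
Conditions: Bu4NF/AcOH (1:1), THF, rt
Reagents that add atoms: none
Why: Buffered fluoride desilylation frees the ring-B hydroxyl before the base-sensitive keto end group is introduced, the buffer protecting the polyenal and the C6' centre.

Step 21
Reactants: 29 the ring-B C25 hydroxy aldehyde; 19 the ring-A keto phosphonium salt (1.3 equiv)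
Product: 31 (6R,3'R,6'R)-3'-hydroxy-ε,ε-caroten-3-one (all-E), via keto ylide 30 (not isolated)
Conditions: 1,2-epoxybutane/EtOH (1:1), 65 °C, 18 h; then heptane, 90 °C (Z → E), crystallise
Reagents that add atoms: none
Why: Wittig olefination under essentially neutral conditions (the epoxide scavenges HBr, so no strong base is ever free) joins the two large fragments at C11=C12; the aldehyde reacts far faster than the enone ketone and the three stereocentres, all set in steps 2–3, are not touched.

## Compound list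

1 | mesityl oxide (4-methylpent-3-en-2-one) | CC(=O)C=C(C)C | starting material
2 | methyl acetoacetate | COC(=O)CC(C)=O | starting material
3 | methyl 2-acetyl-3,3-dimethyl-5-oxohexanoate (racemic Michael adduct) | COC(=O)C(C(C)=O)C(C)(C)CC(C)=O | intermediate (not isolated)
4 | methyl 2,6,6-trimethyl-4-oxocyclohex-2-ene-1-carboxylate (racemic) | COC(=O)C1C(C)=CC(=O)CC1(C)C | intermediate
5 | methyl (1R*,4R*)-4-hydroxy-2,6,6-trimethylcyclohex-2-ene-1-carboxylate (racemic trans; (1R,4R) drawn) | COC(=O)[C@H]1C(C)=C[C@H](O)CC1(C)C | intermediate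
6 | methyl (1R,4R)-4-{[(1S,4R)-4,7,7-trimethyl-3-oxo-2-oxabicyclo[2.2.1]heptane-1-carbonyl]oxy}-2,6,6-trimethylcyclohex-2-ene-1-carboxylate | COC(=O)[C@H]1C(C)=C[C@H](OC(=O)[C@@]23CC[C@@](C)(C(=O)O2)C3(C)C)CC1(C)C | intermediate
7 | methyl (1R,4R)-4-hydroxy-2,6,6-trimethylcyclohex-2-ene-1-carboxylate | COC(=O)[C@H]1C(C)=C[C@H](O)CC1(C)C | intermediate
8 | methyl (1R,4R)-4-[(tert-butyldimethylsilyl)oxy]-2,6,6-trimethylcyclohex-2-ene-1-carboxylate | COC(=O)[C@H]1C(C)=C[C@H](O[Si](C)(C)C(C)(C)C)CC1(C)C | intermediate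
9 | [(1R,4R)-4-[(tert-butyldimethylsilyl)oxy]-2,6,6-trimethylcyclohex-2-en-1-yl]methanol | OC[C@H]1C(C)=C[C@H](O[Si](C)(C)C(C)(C)C)CC1(C)C | intermediate
10 | (1R,4R)-4-[(tert-butyldimethylsilyl)oxy]-2,6,6-trimethylcyclohex-2-ene-1-carbaldehyde | O=C[C@H]1C(C)=C[C@H](O[Si](C)(C)C(C)(C)C)CC1(C)C | intermediate
11 | chloroacetone (1-chloropropan-2-one) | CC(=O)CCl | starting material
12 | (2-oxopropyl)triphenylphosphonium chloride | [Cl-].CC(=O)C[P+](c1ccccc1)(c1ccccc1)c1ccccc1 | intermediate
13 | 1-(triphenyl-λ5-phosphanylidene)propan-2-one | CC(=O)C=P(c1ccccc1)(c1ccccc1)c1ccccc1 | intermediate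
14 | (3E)-4-[(1R,4R)-4-[(tert-butyldimethylsilyl)oxy]-2,6,6-trimethylcyclohex-2-en-1-yl]but-3-en-2-one | CC(=O)/C=C/[C@H]1C(C)=C[C@H](O[Si](C)(C)C(C)(C)C)CC1(C)C | intermediate
15 | (1E)-1-[(1R,4R)-4-[(tert-butyldimethylsilyl)oxy]-2,6,6-trimethylcyclohex-2-en-1-yl]-3-methylpenta-1,4-dien-3-ol (carbinol epimers) | C=CC(C)(O)/C=C/[C@H]1C(C)=C[C@H](O[Si](C)(C)C(C)(C)C)CC1(C)C | intermediate
16 | [(2E,4E)-5-[(1R,4R)-4-[(tert-butyldimethylsilyl)oxy]-2,6,6-trimethylcyclohex-2-en-1-yl]-3-methylpenta-2,4-dien-1-yl]triphenylphosphonium bromide | [Br-].c1ccccc1[P+](c1ccccc1)(c1ccccc1)C/C=C(C)/C=C/[C@H]1C(C)=C[C@H](O[Si](C)(C)C(C)(C)C)CC1(C)C | intermediate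
17 | (1R,4R)-4-[(1E)-3-hydroxy-3-methylpenta-1,4-dien-1-yl]-3,5,5-trimethylcyclohex-2-en-1-ol (side-chain epimers) | C=CC(C)(O)/C=C/[C@H]1C(C)=C[C@H](O)CC1(C)C | intermediate
18 | (4R)-4-[(1E)-3-hydroxy-3-methylpenta-1,4-dien-1-yl]-3,5,5-trimethylcyclohex-2-en-1-one (side-chain epimers) | CC1=CC(=O)CC(C)(C)[C@H]1/C=C/C(C)(O)C=C | intermediate
19 | [(2E,4E)-3-methyl-5-[(1R)-2,6,6-trimethyl-4-oxocyclohex-2-en-1-yl]penta-2,4-dien-1-yl]triphenylphosphonium bromide | [Br-].CC1=CC(=O)CC(C)(C)[C@H]1/C=C/C(C)=C/C[P+](c1ccccc1)(c1ccccc1)c1ccccc1 | intermediate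
20 | (E)-1,4-dibromobut-2-ene | BrC/C=C/CBr | starting material
21 | tetramethyl [(2E)-but-2-ene-1,4-diyl]bis(phosphonate) | COP(=O)(OC)C/C=C/CP(=O)(OC)OC | intermediate
22 | 1,1-dimethoxypropan-2-one | CC(=O)C(OC)OC | starting material
23 | dimethyl [(2E,4E)-6,6-dimethoxy-5-methylhexa-2,4-dien-1-yl]phosphonate | COC(OC)/C(C)=C/C=C/CP(=O)(OC)OC | intermediate (not isolated)
24 | (2E,4E,6E)-1,1,8,8-tetramethoxy-2,7-dimethylocta-2,4,6-triene | COC(OC)/C(C)=C/C=C/C=C(C)/C(OC)OC | intermediate
25 | (2E,4E,6E)-8,8-dimethoxy-2,7-dimethylocta-2,4,6-trienal | O=C/C(C)=C/C=C/C=C(C)/C(OC)OC | intermediate (not isolated)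
26 | (2E,4E,6E)-2,7-dimethylocta-2,4,6-trienedial | O=C/C(C)=C/C=C/C=C(C)/C=O | intermediate
27 | {(2E,4E)-5-[(1R,4R)-4-[(tert-butyldimethylsilyl)oxy]-2,6,6-trimethylcyclohex-2-en-1-yl]-3-methylpenta-2,4-dien-1-ylidene}triphenyl-λ5-phosphane | c1ccccc1P(c1ccccc1)(c1ccccc1)=C/C=C(C)/C=C/[C@H]1C(C)=C[C@H](O[Si](C)(C)C(C)(C)C)CC1(C)C | intermediate (not isolated)
28 | (2E,4E,6E,8E,10E,12E)-13-[(1R,4R)-4-[(tert-butyldimethylsilyl)oxy]-2,6,6-trimethylcyclohex-2-en-1-yl]-2,7,11-trimethyltrideca-2,4,6,8,10,12-hexaenal | O=C/C(C)=C/C=C/C=C(C)/C=C/C=C(C)/C=C/[C@H]1C(C)=C[C@H](O[Si](C)(C)C(C)(C)C)CC1(C)C | intermediate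
29 | (2E,4E,6E,8E,10E,12E)-13-[(1R,4R)-4-hydroxy-2,6,6-trimethylcyclohex-2-en-1-yl]-2,7,11-trimethyltrideca-2,4,6,8,10,12-hexaenal | O=C/C(C)=C/C=C/C=C(C)/C=C/C=C(C)/C=C/[C@H]1C(C)=C[C@H](O)CC1(C)C | intermediate
30 | {(2E,4E)-3-methyl-5-[(1R)-2,6,6-trimethyl-4-oxocyclohex-2-en-1-yl]penta-2,4-dien-1-ylidene}triphenyl-λ5-phosphane | CC1=CC(=O)CC(C)(C)[C@H]1/C=C/C(C)=C/C=P(c1ccccc1)(c1ccccc1)c1ccccc1 | intermediate (not isolated)
31 | (6R,3'R,6'R)-3'-hydroxy-ε,ε-caroten-3-one (all-E) | CC1=CC(=O)CC(C)(C)[C@H]1/C=C/C(C)=C/C=C/C(C)=C/C=C/C=C(C)/C=C/C=C(C)/C=C/[C@H]1C(C)=C[C@H](O)CC1(C)C | target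

## Step count and risks

Total step count: 21.
Longest linear sequence: 13 steps (1–7, 10–12, 19–21; the ring-A line 1–7, 10, 11, 13–15, 21 is equally long).

Steps most likely to fail:

Step 2 (face selectivity of the reduction). If the cis alcohol dominates, the fallback sets out from 4 and returns at 5. Reduce 4 with NaBH4/CeCl3·7H2O (MeOH, −40 °C) and isolate the cis alcohol methyl (1R*,4S*)-4-hydroxy-2,6,6-trimethylcyclohex-2-ene-1-carboxylate F1. Invert its carbinol centre by Mitsunobu esterification (4-nitrobenzoic acid, PPh3, diisopropyl azodicarboxylate, THF, 0 °C) to the trans ester methyl (1R*,4R*)-4-[(4-nitrobenzoyl)oxy]-2,6,6-trimethylcyclohex-2-ene-1-carboxylate F2. Methanolysis (K2CO3, MeOH) then gives 5.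

Step 3 (the camphanates may not separate well). The fallback replaces resolution by catalytic asymmetric reduction; it sets out from 4 and returns at 7, bypassing 5 and 6. Reduce racemic 4 with catecholborane and (S)-tetrahydro-1-methyl-3,3-diphenyl-1H,3H-pyrrolo[1,2-c][1,3,2]oxazaborole (20 mol %, toluene, −78 °C). The catalyst is expected to set the carbinol carbon as R in both enantiomers of the ketone. The (1R) ketone gives 7; the (1S) ketone gives the cis diastereomer methyl (1S,4R)-4-hydroxy-2,6,6-trimethylcyclohex-2-ene-1-carboxylate F3. The two are diastereomers and are separated on silica; F3 can be reoxidised to 4 and recycled. The enantiomeric purity of 7 should be checked, because the (1S) ketone is the mismatched case and could leak some (1S,4S) trans alcohol.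

Step 21 (a ylide carrying the enone end group; possible epimerisation at C6 or low conversion). The fallback unveils the ketone only after the coupling; it sets out from 16 and 28 and returns at 31. Desilylate 16 (HF·pyridine, THF, 0 °C) to [(2E,4E)-5-[(1R,4R)-4-hydroxy-2,6,6-trimethylcyclohex-2-en-1-yl]-3-methylpenta-2,4-dien-1-yl]triphenylphosphonium bromide F4. Couple F4 with 28 (NaOMe, CH2Cl2/MeOH, 0 °C) to (3R,6R,3'R,6'R)-3'-[(tert-butyldimethylsilyl)oxy]-ε,ε-caroten-3-ol F5. Oxidise the only free allylic alcohol with MnO2 (CH2Cl2, rt) to (6R,3'R,6'R)-3'-[(tert-butyldimethylsilyl)oxy]-ε,ε-caroten-3-one F6. Remove the silyl group with Bu4NF/AcOH (THF, rt) to reach 31.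

## Further compounds

F1 | step 2 | methyl (1R*,4S*)-4-hydroxy-2,6,6-trimethylcyclohex-2-ene-1-carboxylate (racemic cis; (1R,4S) drawn) | COC(=O)[C@H]1C(C)=C[C@@H](O)CC1(C)C
F2 | step 2 | methyl (1R*,4R*)-4-[(4-nitrobenzoyl)oxy]-2,6,6-trimethylcyclohex-2-ene-1-carboxylate (racemic trans; (1R,4R) drawn) | COC(=O)[C@H]1C(C)=C[C@H](OC(=O)c2ccc(cc2)[N+](=O)[O-])CC1(C)C
F3 | step 3 | methyl (1S,4R)-4-hydroxy-2,6,6-trimethylcyclohex-2-ene-1-carboxylate | COC(=O)[C@@H]1C(C)=C[C@H](O)CC1(C)C
F4 | step 21 | [(2E,4E)-5-[(1R,4R)-4-hydroxy-2,6,6-trimethylcyclohex-2-en-1-yl]-3-methylpenta-2,4-dien-1-yl]triphenylphosphonium bromide | [Br-].c1ccccc1[P+](c1ccccc1)(c1ccccc1)C/C=C(C)/C=C/[C@H]1C(C)=C[C@H](O)CC1(C)C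
F5 | step 21 | (3R,6R,3'R,6'R)-3'-[(tert-butyldimethylsilyl)oxy]-ε,ε-caroten-3-ol | CC1=C[C@H](O)CC(C)(C)[C@H]1/C=C/C(C)=C/C=C/C(C)=C/C=C/C=C(C)/C=C/C=C(C)/C=C/[C@H]1C(C)=C[C@H](O[Si](C)(C)C(C)(C)C)CC1(C)C
F6 | step 21 | (6R,3'R,6'R)-3'-[(tert-butyldimethylsilyl)oxy]-ε,ε-caroten-3-one | CC1=CC(=O)CC(C)(C)[C@H]1/C=C/C(C)=C/C=C/C(C)=C/C=C/C=C(C)/C=C/C=C(C)/C=C/[C@H]1C(C)=C[C@H](O[Si](C)(C)C(C)(C)C)CC1(C)C
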